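**Assumption:** side-chain carbons are counted C1′ (benzylic CH2) to C16′; the only stereocentre, C13′, is (S) as encoded in the target SMILES (O > C14′ vinyl > C12′ > H). The route is a proposal and has not been run; the sense of induction in step 6 is assigned by analogy and should be confirmed on the first batch (Mosher ester).

**Retrosynthetic overview**
1. No ring is formed: the benzene ring is bought as a cresol derivative. The last three steps only unmask functional groups (silyl ether, then hydroquinone dimethyl ether via the quinone).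
2. Key disconnection C4′–C5′–C6′: a three-component carbonylative union (the new step) of an aryl-bearing allylic chloride (C1′–C4′), CO (C5′) and an alkenylmetal (C6′–C16′) made from a terminal alkyne.
3. The right-hand alkyne comes from iterative alkyne methylalumination and Negishi coupling with a four-carbon homopropargylzinc; this sets the 10′E olefin, and the 6′E olefin is set in the union.
4. C13′ is set first, by catalytic asymmetric propargylation of 3-methylbut-2-enal.
5. The left-hand chloride comes from an aryl bromide and prenyl bromide, then E-selective SeO2 oxidation (2′E olefin).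

**Route**

Step 1
Reactants: 1 4-methoxy-2-methylphenol
Product: 2 2-bromo-4-methoxy-6-methylphenol
Conditions: NBS (1.0 equiv), i-Pr2NH (10 mol%), CH2Cl2, 0 °C
Reagents that add atoms: N-bromosuccinimide O=C1CCC(=O)N1Br
Why: Amine-mediated electrophilic aromatic bromination goes ortho to the free phenol, whose para position is blocked by OMe, so only C6 is brominated.

Step 2
Reactants: 2 2-bromo-4-methoxy-6-methylphenol
Product: 3 1-bromo-2,5-dimethoxy-3-methylbenzene
Conditions: MeI, K2CO3, acetone, reflux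
Reagents that add atoms: iodomethane CI
Why: Williamson O-methylation gives the hydroquinone dimethyl ether, which tolerates the organometallic steps that follow.

Step 3
Reactants: 3 1-bromo-2,5-dimethoxy-3-methylbenzene; 4 1-bromo-3-methylbut-2-ene (prenyl bromide)
Product: 6 2,5-dimethoxy-1-methyl-3-(3-methylbut-2-en-1-yl)benzene, via aryllithium 5 (not isolated)
Conditions: n-BuLi (1.05 equiv), THF, −78 °C; then 4, CuBr·SMe2 (10 mol%), −78 °C to rt
Reagents that add atoms: none
Why: Br–Li exchange gives the aryllithium, which undergoes copper-catalysed SN2 allylation at the unsubstituted carbon of the primary prenyl bromide.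

Step 4
Reactants: 6 2,5-dimethoxy-1-methyl-3-(3-methylbut-2-en-1-yl)benzene
Product: 7 (2E)-4-(2,5-dimethoxy-3-methylphenyl)-2-methylbut-2-en-1-ol
Conditions: SeO2 (0.3 equiv), t-BuOOH (2 equiv), salicylic acid (10 mol%), CH2Cl2, 0 °C to rt, stopped at about 70% conversion, 6 recycled
Reagents that add atoms: tert-butyl hydroperoxide CC(C)(C)OO (terminal oxidant); selenium dioxide O=[Se]=O (catalytic oxygen carrier)
Why: SeO2 allylic oxidation (ene reaction, then [2,3]-sigmatropic shift) hydroxylates the methyl group trans to the chain of the trisubstituted olefin, giving the E-allylic alcohol (the 2′E olefin).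

Step 5
Reactants: 7 (2E)-4-(2,5-dimethoxy-3-methylphenyl)-2-methylbut-2-en-1-ol
Product: 8 1-[(2E)-4-chloro-3-methylbut-2-en-1-yl]-2,5-dimethoxy-3-methylbenzene
Conditions: NCS, Me2S, CH2Cl2, −20 to 0 °C
Reagents that add atoms: N-chlorosuccinimide O=C1CCC(=O)N1Cl
Why: Corey–Kim chlorination (alkoxysulfonium ion, SN2 by chloride) converts the primary allylic alcohol to the chloride without allylic transposition or E/Z change.

Step 6
Reactants: 9 3-methylbut-2-enal; 10 4,4,5,5-tetramethyl-2-(propa-1,2-dien-1-yl)-1,3,2-dioxaborolane (allenylboronic acid pinacol ester)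
Product: 12 (4S)-2-methylhept-2-en-6-yn-4-ol, via borate ester 11 (not isolated)
Conditions: (S)-TRIP [(S)-3,3′-bis(2,4,6-triisopropylphenyl)-1,1′-binaphthyl-2,2′-diyl hydrogen phosphate] (5 mol%), 4 Å molecular sieves, toluene, −20 °C; aqueous work-up
Reagents that add atoms: none
Why: Chiral phosphoric acid-catalysed propargylation of the aldehyde: the allenylboronate reacts through a closed six-membered SE2′ transition state in which the (S)-acid hydrogen-bonds the boronate oxygen and shields the Re face, so the allene terminus adds to the Si face of the enal and sets the (S)-carbinol (later C13′).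

Step 7
Reactants: 12 (4S)-2-methylhept-2-en-6-yn-4-ol
Product: 13 tert-butyldimethyl{[(4S)-2-methylhept-2-en-6-yn-4-yl]oxy}silane
Conditions: TBSCl, imidazole, DMF, rt
Reagents that add atoms: tert-butyldimethylsilyl chloride CC(C)(C)[Si](C)(C)Cl
Why: Standard silylation protects the secondary allylic alcohol against the alanes and organozincs used later and leaves the stereocentre untouched.

Step 8
Reactants: 13 tert-butyldimethyl{[(4S)-2-methylhept-2-en-6-yn-4-yl]oxy}silane
Product: 15 tert-butyl{[(1E,4S)-1-iodo-2,6-dimethylhepta-1,5-dien-4-yl]oxy}dimethylsilane, via alkenylalane 14 (not isolated)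
Conditions: Me3Al (2.0 equiv), Cp2ZrCl2 (0.25 equiv), CH2Cl2, 0 °C to rt; then I2, THF, −30 to 0 °C
Reagents that add atoms: trimethylaluminium C[Al](C)C; iodine II
Why: Zirconium-catalysed methylalumination (Negishi carboalumination) adds Me and Al syn across the terminal alkyne with Me on the internal carbon, and iodinolysis with retention gives the E-alkenyl iodide (the 10′E olefin).

Step 9
Reactants: 15 tert-butyl{[(1E,4S)-1-iodo-2,6-dimethylhepta-1,5-dien-4-yl]oxy}dimethylsilane; 16 (4-bromobut-1-yn-1-yl)trimethylsilane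
Product: 18 tert-butyl{[(4S,6E)-2,6-dimethyl-11-(trimethylsilyl)undeca-2,6-dien-10-yn-4-yl]oxy}dimethylsilane, via alkylzinc bromide 17 (not isolated)
Conditions: 16, Zn dust, LiCl, THF, 50 °C; then 15, Pd(PPh3)4 (3 mol%), THF, rt
Reagents that add atoms: none
Why: Negishi sp3–sp2 cross-coupling of the homopropargylzinc reagent with the alkenyl iodide proceeds with retention of olefin geometry and installs C6′–C9′ as a silyl-capped alkyne.

Step 10
Reactants: 18 tert-butyl{[(4S,6E)-2,6-dimethyl-11-(trimethylsilyl)undeca-2,6-dien-10-yn-4-yl]oxy}dimethylsilane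
Product: 19 tert-butyl{[(4S,6E)-2,6-dimethylundeca-2,6-dien-10-yn-4-yl]oxy}dimethylsilane
Conditions: K2CO3 (0.3 equiv), MeOH, rt
Reagents that add atoms: none
Why: Methoxide-catalysed methanolysis of the alkynyl–silicon bond frees the terminal alkyne while the hindered secondary TBS ether stays.

Step 11
Reactants: 19 tert-butyl{[(4S,6E)-2,6-dimethylundeca-2,6-dien-10-yn-4-yl]oxy}dimethylsilane; 8 1-[(2E)-4-chloro-3-methylbut-2-en-1-yl]-2,5-dimethoxy-3-methylbenzene
Product: 22 (2E,6E,10E,13S)-13-[(tert-butyldimethylsilyl)oxy]-1-(2,5-dimethoxy-3-methylphenyl)-3,7,11,15-tetramethylhexadeca-2,6,10,14-tetraen-5-one, via alkenylalane 20 (not isolated), via alkenylzinc chloride 21 (not isolated)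
Conditions: Me3Al (2.0 equiv), Cp2ZrCl2 (0.2 equiv), CH2Cl2, 0 °C to rt; volatiles removed in vacuo; ZnCl2 (1.1 equiv), THF, 0 °C; then 8 (0.9 equiv), Pd(PPh3)4 (5 mol%), CO (3 atm), THF–DMPU 4:1, 0 °C to rt; cold pH 7 phosphate buffer quench
Reagents that add atoms: trimethylaluminium C[Al](C)C; carbon monoxide [C-]#[O+]
Why: Proposed new method: a one-pot alkyne methylalumination and palladium-catalysed three-component carbonylative allylation; syn-methylalumination fixes the 6′E olefin, ZnCl2 turns alane 20 into alkenylzinc 21, chloride 8 adds oxidatively to zerovalent palladium to give an η3-allyl complex that takes up the alkenyl group, and because C–C reductive elimination from η3-allyl(alkenyl)palladium is slow without a π-acid, CO binds, inserts into the Pd–alkenyl bond and the acyl(allyl)palladium eliminates at the unsubstituted allyl terminus C4′, forming C4′–C5′ and C5′–C6′ with both E-olefins retained and the β,γ-olefin left out of conjugation; the closest known reaction types are the carbonylative Stille coupling of allylic chlorides with alkenylstannanes and the palladium-catalysed coupling of alkylzinc halides, CO and allylic esters, neither of which has been shown with alkenylalanes or alkenylzincs made by alkyne carboalumination.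

Step 12
Reactants: 22 (2E,6E,10E,13S)-13-[(tert-butyldimethylsilyl)oxy]-1-(2,5-dimethoxy-3-methylphenyl)-3,7,11,15-tetramethylhexadeca-2,6,10,14-tetraen-5-one
Product: 23 (2E,6E,10E,13S)-1-(2,5-dimethoxy-3-methylphenyl)-13-hydroxy-3,7,11,15-tetramethylhexadeca-2,6,10,14-tetraen-5-one
Conditions: HF·pyridine, pyridine, THF, 0 °C to rt
Reagents that add atoms: none
Why: Pyridine-buffered HF cleaves the secondary TBS ether without base, so the β,γ-unsaturated ketone is not isomerised into conjugation and the allylic carbinol is not ionised.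

Step 13
Reactants: 23 (2E,6E,10E,13S)-1-(2,5-dimethoxy-3-methylphenyl)-13-hydroxy-3,7,11,15-tetramethylhexadeca-2,6,10,14-tetraen-5-one
Product: 24 2-[(2E,6E,10E,13S)-13-hydroxy-3,7,11,15-tetramethyl-5-oxohexadeca-2,6,10,14-tetraen-1-yl]-6-methylcyclohexa-2,5-diene-1,4-dione
Conditions: (NH4)2Ce(NO3)6 (2.5 equiv), pyridine-2,6-dicarboxylic acid N-oxide (2.5 equiv), MeCN–H2O 2:1, 0 °C, 15 min
Reagents that add atoms: water O
Why: Oxidative demethylation of the hydroquinone dimethyl ether by tetravalent cerium (two one-electron oxidations, water adds to the arene radical cation, methanol leaves) gives the p-quinone within minutes at 0 °C, with the N-oxide diacid buffering the medium for the allylic alcohol and the skipped enone.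

Step 14
Reactants: 24 2-[(2E,6E,10E,13S)-13-hydroxy-3,7,11,15-tetramethyl-5-oxohexadeca-2,6,10,14-tetraen-1-yl]-6-methylcyclohexa-2,5-diene-1,4-dione
Product: 25 2-[(2E,6E,10E,13S)-13-hydroxy-3,7,11,15-tetramethyl-5-oxohexadeca-2,6,10,14-tetraen-1-yl]-6-methylbenzene-1,4-diol (CNP0251818.1)
Conditions: Na2S2O4 (excess, aq.), Et2O–H2O, rt, argon, degassed solvents
Reagents that add atoms: none
Why: Dithionite reduces the quinone to the hydroquinone under neutral two-phase conditions that leave the ketone, the olefins and the carbinol untouched.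

**Compound list**
1 | 4-methoxy-2-methylphenol | COc1ccc(O)c(C)c1 | starting material
2 | 2-bromo-4-methoxy-6-methylphenol | COc1cc(C)c(O)c(Br)c1 | intermediate
3 | 1-bromo-2,5-dimethoxy-3-methylbenzene | COc1cc(C)c(OC)c(Br)c1 | intermediate
4 | 1-bromo-3-methylbut-2-ene | CC(C)=CCBr | starting material
5 | (2,5-dimethoxy-3-methylphenyl)lithium | [Li]c1cc(OC)cc(C)c1OC | intermediate
6 | 2,5-dimethoxy-1-methyl-3-(3-methylbut-2-en-1-yl)benzene | CC(C)=CCc1cc(OC)cc(C)c1OC | intermediate
7 | (2E)-4-(2,5-dimethoxy-3-methylphenyl)-2-methylbut-2-en-1-ol | OC/C(C)=C/Cc1cc(OC)cc(C)c1OC | intermediate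
8 | 1-[(2E)-4-chloro-3-methylbut-2-en-1-yl]-2,5-dimethoxy-3-methylbenzene | ClC/C(C)=C/Cc1cc(OC)cc(C)c1OC | intermediate
9 | 3-methylbut-2-enal | CC(C)=CC=O | starting material
10 | 4,4,5,5-tetramethyl-2-(propa-1,2-dien-1-yl)-1,3,2-dioxaborolane | C=C=CB1OC(C)(C)C(C)(C)O1 | starting material
11 | 4,4,5,5-tetramethyl-2-{[(4S)-2-methylhept-2-en-6-yn-4-yl]oxy}-1,3,2-dioxaborolane | CC(C)=C[C@@H](OB1OC(C)(C)C(C)(C)O1)CC#C | intermediate
12 | (4S)-2-methylhept-2-en-6-yn-4-ol | CC(C)=C[C@@H](O)CC#C | intermediate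
13 | tert-butyldimethyl{[(4S)-2-methylhept-2-en-6-yn-4-yl]oxy}silane | CC(C)=C[C@@H](O[Si](C)(C)C(C)(C)C)CC#C | intermediate
14 | {(1E,4S)-4-[(tert-butyldimethylsilyl)oxy]-2,6-dimethylhepta-1,5-dien-1-yl}dimethylalumane | CC(C)=C[C@@H](O[Si](C)(C)C(C)(C)C)C/C(C)=C/[Al](C)C | intermediate
15 | tert-butyl{[(1E,4S)-1-iodo-2,6-dimethylhepta-1,5-dien-4-yl]oxy}dimethylsilane | CC(C)=C[C@@H](O[Si](C)(C)C(C)(C)C)C/C(C)=C/I | intermediate
16 | (4-bromobut-1-yn-1-yl)trimethylsilane | C[Si](C)(C)C#CCCBr | starting material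
17 | bromo[4-(trimethylsilyl)but-3-yn-1-yl]zinc | C[Si](C)(C)C#CCC[Zn]Br | intermediate
18 | tert-butyl{[(4S,6E)-2,6-dimethyl-11-(trimethylsilyl)undeca-2,6-dien-10-yn-4-yl]oxy}dimethylsilane | CC(C)=C[C@@H](O[Si](C)(C)C(C)(C)C)C/C(C)=C/CCC#C[Si](C)(C)C | intermediate
19 | tert-butyl{[(4S,6E)-2,6-dimethylundeca-2,6-dien-10-yn-4-yl]oxy}dimethylsilane | CC(C)=C[C@@H](O[Si](C)(C)C(C)(C)C)C/C(C)=C/CCC#C | intermediate
20 | {(1E,5E,8S)-8-[(tert-butyldimethylsilyl)oxy]-2,6,10-trimethylundeca-1,5,9-trien-1-yl}dimethylalumane | CC(C)=C[C@@H](O[Si](C)(C)C(C)(C)C)C/C(C)=C/CC/C(C)=C/[Al](C)C | intermediate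
21 | chloro{(1E,5E,8S)-8-[(tert-butyldimethylsilyl)oxy]-2,6,10-trimethylundeca-1,5,9-trien-1-yl}zinc | CC(C)=C[C@@H](O[Si](C)(C)C(C)(C)C)C/C(C)=C/CC/C(C)=C/[Zn]Cl | intermediate
22 | (2E,6E,10E,13S)-13-[(tert-butyldimethylsilyl)oxy]-1-(2,5-dimethoxy-3-methylphenyl)-3,7,11,15-tetramethylhexadeca-2,6,10,14-tetraen-5-one | CC(C)=C[C@@H](O[Si](C)(C)C(C)(C)C)C/C(C)=C/CC/C(C)=C/C(=O)C/C(C)=C/Cc1cc(OC)cc(C)c1OC | intermediate
23 | (2E,6E,10E,13S)-1-(2,5-dimethoxy-3-methylphenyl)-13-hydroxy-3,7,11,15-tetramethylhexadeca-2,6,10,14-tetraen-5-one | CC(C)=C[C@@H](O)C/C(C)=C/CC/C(C)=C/C(=O)C/C(C)=C/Cc1cc(OC)cc(C)c1OC | intermediate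
24 | 2-[(2E,6E,10E,13S)-13-hydroxy-3,7,11,15-tetramethyl-5-oxohexadeca-2,6,10,14-tetraen-1-yl]-6-methylcyclohexa-2,5-diene-1,4-dione | CC(C)=C[C@@H](O)C/C(C)=C/CC/C(C)=C/C(=O)C/C(C)=C/CC1=CC(=O)C=C(C)C1=O | intermediate
25 | 2-[(2E,6E,10E,13S)-13-hydroxy-3,7,11,15-tetramethyl-5-oxohexadeca-2,6,10,14-tetraen-1-yl]-6-methylbenzene-1,4-diol | CC(C)=C[C@@H](O)C/C(C)=C/CC/C(C)=C/C(=O)C/C(C)=C/Cc1cc(O)cc(C)c1O | target

**Step count**
Total: 14 steps. Longest linear sequence: 9 steps (9 to 25 through steps 6–14; the arene branch 1 to 25 through steps 1–5 and 11–14 is equally long).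

**Three steps most likely to fail**

Step 11 (the proposed new carbonylative union). Likely failure modes are direct allyl–alkenyl coupling without CO uptake, methyl transfer from aluminium, and Lewis-acid isomerisation of the product into the conjugated dienone. The fallback uses known chemistry, sets out from 19 and 8 and comes back at 22. Alkyne 19 is methylaluminated as before to alane 20, which is converted with n-BuLi into lithium butyl{(1E,5E,8S)-8-[(tert-butyldimethylsilyl)oxy]-2,6,10-trimethylundeca-1,5,9-trien-1-yl}dimethylaluminate F1 and trapped with paraformaldehyde to give (2E,6E,9S)-9-[(tert-butyldimethylsilyl)oxy]-3,7,11-trimethyldodeca-2,6,10-trien-1-ol F2. MnO2 in CH2Cl2 oxidises this to (2E,6E,9S)-9-[(tert-butyldimethylsilyl)oxy]-3,7,11-trimethyldodeca-2,6,10-trienal F3. Chloride 8 is treated at −78 °C in THF with activated barium (from BaI2 and lithium biphenylide) to give chloro[(2E)-4-(2,5-dimethoxy-3-methylphenyl)-2-methylbut-2-en-1-yl]barium F4. This allylbarium adds to the aldehyde of F3 through its unsubstituted α-carbon with retention of the E-olefin, a known property of allylbarium reagents, giving (2E,6E,10E,13S)-13-[(tert-butyldimethylsilyl)oxy]-1-(2,5-dimethoxy-3-methylphenyl)-3,7,11,15-tetramethylhexadeca-2,6,10,14-tetraen-5-ol F5 as both C5 epimers. Dess–Martin periodinane with NaHCO3 in CH2Cl2 then gives ketone 22.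

Step 13 (oxidative demethylation on the fully functionalised chain). The acidic oxidant may ionise the allylic carbinol or move the β,γ-olefin into conjugation. The fallback moves the oxidation to a simple early intermediate and ends with a fluoride deprotection; it sets out from 6 and comes back at 25. Arene 6 is oxidised with (NH4)2Ce(NO3)6 in MeCN–H2O to 2-methyl-6-(3-methylbut-2-en-1-yl)cyclohexa-2,5-diene-1,4-dione F6. Na2S2O4 reduces it to 2-methyl-6-(3-methylbut-2-en-1-yl)benzene-1,4-diol F7, and TBSCl with imidazole gives 1,4-bis[(tert-butyldimethylsilyl)oxy]-2-methyl-6-(3-methylbut-2-en-1-yl)benzene F8. SeO2 with t-BuOOH gives (2E)-4-{2,5-bis[(tert-butyldimethylsilyl)oxy]-3-methylphenyl}-2-methylbut-2-en-1-ol F9, and NCS with Me2S gives 1,4-bis[(tert-butyldimethylsilyl)oxy]-2-[(2E)-4-chloro-3-methylbut-2-en-1-yl]-6-methylbenzene F10. Union with alkyne 19 under the conditions of step 11 (or by the barium sequence above) gives (2E,6E,10E,13S)-1-{2,5-bis[(tert-butyldimethylsilyl)oxy]-3-methylphenyl}-13-[(tert-butyldimethylsilyl)oxy]-3,7,11,15-tetramethylhexadeca-2,6,10,14-tetraen-5-one F11. Global desilylation with TBAF buffered 1:1 with AcOH in degassed THF at 0 °C to rt then gives 25 directly.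

Step 6 (asymmetric propargylation of a β,β-disubstituted enal). The enantiomeric excess may be insufficient, and the facial sense is assigned by analogy. The fallback replaces asymmetric catalysis by a resolution; it sets out from 9 and comes back at 12. Zinc-mediated Barbier addition of propargyl bromide in THF with aqueous NH4Cl, through bromo(propa-1,2-dien-1-yl)zinc F12, gives racemic 2-methylhept-2-en-6-yn-4-ol F13. Sharpless kinetic resolution (Ti(OiPr)4, D-(−)-diisopropyl tartrate, t-BuOOH, 4 Å molecular sieves, CH2Cl2, −20 °C, run to about 60% conversion) epoxidises the (R)-enantiomer to (1R)-1-[(2S)-3,3-dimethyloxiran-2-yl]but-3-yn-1-ol F14, which is removed by chromatography. The unreacted alcohol is (S)-12. The same resolution can be used to raise the enantiomeric excess of material from step 6.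

**Further compounds**
F1 | step 11 | lithium butyl{(1E,5E,8S)-8-[(tert-butyldimethylsilyl)oxy]-2,6,10-trimethylundeca-1,5,9-trien-1-yl}dimethylaluminate | CC(C)=C[C@@H](O[Si](C)(C)C(C)(C)C)C/C(C)=C/CC/C(C)=C/[Al-](C)(C)CCCC.[Li+]
F2 | step 11 | (2E,6E,9S)-9-[(tert-butyldimethylsilyl)oxy]-3,7,11-trimethyldodeca-2,6,10-trien-1-ol | CC(C)=C[C@@H](O[Si](C)(C)C(C)(C)C)C/C(C)=C/CC/C(C)=C/CO
F3 | step 11 | (2E,6E,9S)-9-[(tert-butyldimethylsilyl)oxy]-3,7,11-trimethyldodeca-2,6,10-trienal | CC(C)=C[C@@H](O[Si](C)(C)C(C)(C)C)C/C(C)=C/CC/C(C)=C/C=O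
F4 | step 11 | chloro[(2E)-4-(2,5-dimethoxy-3-methylphenyl)-2-methylbut-2-en-1-yl]barium | Cl[Ba]C/C(C)=C/Cc1cc(OC)cc(C)c1OC
F5 | step 11 | (2E,6E,10E,13S)-13-[(tert-butyldimethylsilyl)oxy]-1-(2,5-dimethoxy-3-methylphenyl)-3,7,11,15-tetramethylhexadeca-2,6,10,14-tetraen-5-ol (both C5 epimers) | CC(C)=C[C@@H](O[Si](C)(C)C(C)(C)C)C/C(C)=C/CC/C(C)=C/C(O)C/C(C)=C/Cc1cc(OC)cc(C)c1OC
F6 | step 13 | 2-methyl-6-(3-methylbut-2-en-1-yl)cyclohexa-2,5-diene-1,4-dione | CC(C)=CCC1=CC(=O)C=C(C)C1=O
F7 | step 13 | 2-methyl-6-(3-methylbut-2-en-1-yl)benzene-1,4-diol | CC(C)=CCc1cc(O)cc(C)c1O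
F8 | step 13 | 1,4-bis[(tert-butyldimethylsilyl)oxy]-2-methyl-6-(3-methylbut-2-en-1-yl)benzene | CC(C)=CCc1cc(O[Si](C)(C)C(C)(C)C)cc(C)c1O[Si](C)(C)C(C)(C)C
F9 | step 13 | (2E)-4-{2,5-bis[(tert-butyldimethylsilyl)oxy]-3-methylphenyl}-2-methylbut-2-en-1-ol | OC/C(C)=C/Cc1cc(O[Si](C)(C)C(C)(C)C)cc(C)c1O[Si](C)(C)C(C)(C)C
F10 | step 13 | 1,4-bis[(tert-butyldimethylsilyl)oxy]-2-[(2E)-4-chloro-3-methylbut-2-en-1-yl]-6-methylbenzene | ClC/C(C)=C/Cc1cc(O[Si](C)(C)C(C)(C)C)cc(C)c1O[Si](C)(C)C(C)(C)C
F11 | step 13 | (2E,6E,10E,13S)-1-{2,5-bis[(tert-butyldimethylsilyl)oxy]-3-methylphenyl}-13-[(tert-butyldimethylsilyl)oxy]-3,7,11,15-tetramethylhexadeca-2,6,10,14-tetraen-5-one | CC(C)=C[C@@H](O[Si](C)(C)C(C)(C)C)C/C(C)=C/CC/C(C)=C/C(=O)C/C(C)=C/Cc1cc(O[Si](C)(C)C(C)(C)C)cc(C)c1O[Si](C)(C)C(C)(C)C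
F12 | step 6 | bromo(propa-1,2-dien-1-yl)zinc | C=C=C[Zn]Br
F13 | step 6 | racemic 2-methylhept-2-en-6-yn-4-ol | CC(C)=CC(O)CC#C
F14 | step 6 | (1R)-1-[(2S)-3,3-dimethyloxiran-2-yl]but-3-yn-1-ol | CC1(C)O[C@H]1[C@H](O)CC#C
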